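**Plan**
- The retrosynthesis first cuts the two 3-methylbutanoate C–O bonds, giving a diol whose two carbinol carbons trace back to a methyl ester on ring B and a protecting ester on the chain.
- Ring B (S1', C2'–C5') is a 2,5-disubstituted thiophene with hydrogen at C3' and C4' and one oxygenated carbon on C5'. It is opened at S1'–C2' and C4'–C5' into a β-chloroenal on ring A and methyl sulfanylacetate, whose CH2 becomes C5' and whose ester carbon becomes the CH2O carbon.
- The chloroenal goes back to the acetyl group of 2-acetyl-5-bromothiophene, and the ring A–alkyne bond to a Sonogashira coupling with O-acylated but-3-yn-1-ol.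
- Forward: ring A is bought, the chain is attached (steps 1–2), the acetyl group becomes the chloroenal (step 3), ring B is closed (step 4), then reduction and twofold acylation follow (steps 5–6).
- Stereochemistry: the target has no stereocentre. Only the Z geometry of the chloroenal matters, and it is consumed when ring B aromatises.

Key step: step 4

Remark on the chemistry: the chain isovalerate put on in step 1 protects the hydroxyl group through steps 2–4 and is given up in step 5. Acid chloride 2 is therefore used once in step 1 and twice in step 6, where one molecule is entered as reactant and the second as an atom-adding reagent. Ring A is the thiophene carrying the butynyl chain and ring B the one carrying the oxygenated one-carbon group, whatever the locants in the systematic names.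

**Route**

Step 1
Reactants: 1 but-3-yn-1-ol; 2 3-methylbutanoyl chloride
Product: 3 but-3-yn-1-yl 3-methylbutanoate
Conditions: Et3N (1.5 equiv), DMAP (5 mol %), CH2Cl2, 0 °C to rt
Reagents that add atoms: none
Why: DMAP-catalysed O-acylation of a primary alcohol by an acid chloride (nucleophilic acyl substitution) should be clean, and the ester shields the hydroxyl group from POCl3 in step 3 while leaving the terminal alkyne free for step 2.

Step 2
Reactants: 3 but-3-yn-1-yl 3-methylbutanoate; 4 1-(5-bromothiophen-2-yl)ethan-1-one (2-acetyl-5-bromothiophene)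
Product: 5 4-(5-acetylthiophen-2-yl)but-3-yn-1-yl 3-methylbutanoate
Conditions: Pd(PPh3)2Cl2 (2 mol %), CuI (4 mol %), Et3N, THF, degassed, 50 °C
Reagents that add atoms: none
Why: In this Sonogashira coupling the acetyl group makes the C–Br bond of 4 electron-poor and eases oxidative addition to zerovalent palladium (formed in the flask from the divalent palladium precatalyst), and the amine conditions leave ketone and ester untouched.

Step 3
Reactants: 5 4-(5-acetylthiophen-2-yl)but-3-yn-1-yl 3-methylbutanoate
Product: 7 (2Z)-3-chloro-3-{5-[4-(3-methylbutanoyloxy)but-1-yn-1-yl]thiophen-2-yl}prop-2-enal, via iminium chloride 6 (not isolated)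
Conditions: POCl3 (3 equiv), DMF, 0 °C then 55 °C; then ice-water
Reagents that add atoms: N,N-dimethylformamide CN(C)C=O; phosphoryl chloride O=P(Cl)(Cl)Cl; water O
Why: In this Vilsmeier–Haack–Arnold haloformylation of an aryl methyl ketone the chloroiminium ion from POCl3 and DMF formylates the enolised acetyl group and exchanges the carbonyl oxygen for chloride to give 6, whose hydrolysis should deliver the enal in the favoured Z form (thienyl anti to the formyl group), while the ester and the alkyne on the acyl-deactivated thiophene are expected to stay inert at this temperature.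

Step 4
Reactants: 7 (2Z)-3-chloro-3-{5-[4-(3-methylbutanoyloxy)but-1-yn-1-yl]thiophen-2-yl}prop-2-enal; 8 methyl sulfanylacetate
Product: 11 methyl 5-{5-[4-(3-methylbutanoyloxy)but-1-yn-1-yl]thiophen-2-yl}thiophene-2-carboxylate, via vinyl sulfide 9 (not isolated), via aldol adduct 10 (not isolated)
Conditions: K2CO3 (2 equiv), DMF, 0 °C to rt, then 60 °C
Reagents that add atoms: none
Why: K2CO3 converts 8 into its thiolate, which substitutes the vinylic chloride of 7 by conjugate addition and loss of chloride, making the S–C2' bond and leaving sulfur cis to the formyl group in 9. Carbonate then removes a proton from the SCH2CO2Me group, and the ester enolate closes onto the formyl carbon in a 5-exo-trig (enolexo) aldol reaction that makes C4'–C5' and gives 10, which dehydrates to aromatic ring B. The closest known reaction is the Fiesselmann-type thiophene synthesis from β-chlorovinyl aldehydes and sulfanylacetic esters. No stereocentre survives, because the two sp3 carbons of 10 arise as a mixture and both become sp2 on dehydration. The selectivity needed is regiochemical (sulfur at C2', carbon at C4'), and it is set by the 1,3-relationship of chlorine and formyl group in 7 together with the preference of the soft sulfur nucleophile for the β-carbon over the carbonyl carbon. The alkyne and the chain ester should be spectators in alcohol-free carbonate/DMF, and the two CH units of the enal become C3'–H and C4'–H, so ring B needs no later adjustment.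

Step 5
Reactants: 11 methyl 5-{5-[4-(3-methylbutanoyloxy)but-1-yn-1-yl]thiophen-2-yl}thiophene-2-carboxylate
Product: 12 4-[5'-(hydroxymethyl)-2,2'-bithiophen-5-yl]but-3-yn-1-ol
Conditions: i-Bu2AlH (5 equiv), CH2Cl2, −78 °C to 0 °C; then aq. KNaC4H4O6 (potassium sodium tartrate)
Reagents that add atoms: none
Why: Ester-to-alcohol reduction by i-Bu2AlH should convert the ring B methyl ester into the hydroxymethyl group and cleave the chain ester in the same operation, and the internal alkyne is not expected to undergo hydroalumination at or below 0 °C.

Step 6
Reactants: 12 4-[5'-(hydroxymethyl)-2,2'-bithiophen-5-yl]but-3-yn-1-ol; 2 3-methylbutanoyl chloride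
Product: 13 4-{5'-[(3-methylbutanoyloxy)methyl]-2,2'-bithiophen-5-yl}but-3-yn-1-yl 3-methylbutanoate
Conditions: 2 (2.5 equiv in total), Et3N (3.5 equiv), DMAP (10 mol %), CH2Cl2, 0 °C to rt
Reagents that add atoms: 3-methylbutanoyl chloride (the second equivalent of 2) CC(C)CC(Cl)=O
Why: Twofold DMAP-catalysed O-acylation (nucleophilic acyl substitution), in which one molecule of 2 esterifies the homopropargylic alcohol and a second the thienylmethyl alcohol while excess amine traps both equivalents of HCl and so spares the acid-sensitive thienylmethyl ester, should give the target directly.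

**Compound list**

1 | but-3-yn-1-ol | C#CCCO | starting material
2 | 3-methylbutanoyl chloride | CC(C)CC(Cl)=O | starting material
3 | but-3-yn-1-yl 3-methylbutanoate | CC(C)CC(=O)OCCC#C | intermediate
4 | 1-(5-bromothiophen-2-yl)ethan-1-one (2-acetyl-5-bromothiophene) | CC(=O)c1ccc(Br)s1 | starting material
5 | 4-(5-acetylthiophen-2-yl)but-3-yn-1-yl 3-methylbutanoate | CC(=O)c1ccc(C#CCCOC(=O)CC(C)C)s1 | intermediate
6 | [(2Z)-3-chloro-3-{5-[4-(3-methylbutanoyloxy)but-1-yn-1-yl]thiophen-2-yl}prop-2-en-1-ylidene]dimethylammonium chloride (not isolated) | C[N+](C)=C/C=C(\Cl)c1ccc(C#CCCOC(=O)CC(C)C)s1.[Cl-] | intermediate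
7 | (2Z)-3-chloro-3-{5-[4-(3-methylbutanoyloxy)but-1-yn-1-yl]thiophen-2-yl}prop-2-enal | O=C/C=C(\Cl)c1ccc(C#CCCOC(=O)CC(C)C)s1 | intermediate
8 | methyl sulfanylacetate | COC(=O)CS | starting material
9 | methyl {[(1Z)-3-oxo-1-{5-[4-(3-methylbutanoyloxy)but-1-yn-1-yl]thiophen-2-yl}prop-1-en-1-yl]sulfanyl}acetate (not isolated) | O=C/C=C(\SCC(=O)OC)c1ccc(C#CCCOC(=O)CC(C)C)s1 | intermediate
10 | methyl 3-hydroxy-5-{5-[4-(3-methylbutanoyloxy)but-1-yn-1-yl]thiophen-2-yl}-2,3-dihydrothiophene-2-carboxylate (not isolated; mixture of diastereomers, both centres lost on dehydration) | COC(=O)C1SC(c2ccc(C#CCCOC(=O)CC(C)C)s2)=CC1O | intermediate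
11 | methyl 5-{5-[4-(3-methylbutanoyloxy)but-1-yn-1-yl]thiophen-2-yl}thiophene-2-carboxylate | COC(=O)c1ccc(-c2ccc(C#CCCOC(=O)CC(C)C)s2)s1 | intermediate
12 | 4-[5'-(hydroxymethyl)-2,2'-bithiophen-5-yl]but-3-yn-1-ol | OCCC#Cc1ccc(-c2ccc(CO)s2)s1 | intermediate
13 | 4-{5'-[(3-methylbutanoyloxy)methyl]-2,2'-bithiophen-5-yl}but-3-yn-1-yl 3-methylbutanoate | CC(C)CC(=O)OCCC#Cc1ccc(-c2ccc(COC(=O)CC(C)C)s2)s1 | target

**Step count and risks**

Total step count: 6. Longest linear sequence: 6 steps (1 → 3 → 5 → 7 → 11 → 12 → 13).

Steps most likely to fail:

1. Step 3. The chloroiminium reagent or the HCl it releases may attack the thiophene-conjugated triple bond in competition with haloformylation of the acetyl group. The enal may also form as an E/Z mixture, of which only the Z form can close ring B. The fallback builds ring B before the alkyne is present; it sets out from 4 and rejoins the route at 11. Haloformylation of 4 (POCl3, DMF, then water) would give, through iminium chloride F1, (2Z)-3-(5-bromothiophen-2-yl)-3-chloroprop-2-enal F2. The same annulation with 8 (K2CO3, DMF) would lead through vinyl sulfide F3 and aldol adduct F4 to methyl 5-(5-bromothiophen-2-yl)thiophene-2-carboxylate F5. Sonogashira coupling of F5 with 3 (Pd(PPh3)2Cl2, CuI, Et3N, THF) would then give 11.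

2. Step 4. A second thiolate may add to the enal of the vinyl sulfide, the aldol adduct may stall before dehydration, or the basic thiolate medium may attack the chain ester. Loss of that acyl group alone would be tolerable, since step 5 removes it anyway. The fallback joins the two thiophenes by cross-coupling instead of building ring B; it sets out from 3 and rejoins the route at 11. Sonogashira coupling of 3 with 2-bromo-5-iodothiophene (Brc1ccc(I)s1) at the carbon–iodine bond (Pd(PPh3)2Cl2, CuI, Et3N, THF, rt) would give 4-(5-bromothiophen-2-yl)but-3-yn-1-yl 3-methylbutanoate F6. Suzuki–Miyaura coupling of F6 with [5-(methoxycarbonyl)thiophen-2-yl]boronic acid (COC(=O)c1ccc(B(O)O)s1; Pd(PPh3)4, K3PO4, dioxane/H2O, 70 °C) would give 11.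

3. Step 6. The thienylmethyl C–O bond may ionise to a bithiophene-stabilised cation in the presence of acid chloride and ammonium chloride, leading to chloride substitution or oligomerisation, and the second acylation may remain incomplete. The fallback changes the acyl donor and its activation; it sets out from 12 and arrives at 13. Steglich esterification with 3-methylbutanoic acid (CC(C)CC(O)=O), N,N'-dicyclohexylcarbodiimide and catalytic DMAP in CH2Cl2 at 0 °C to rt generates no chloride and no strong acid. It makes no new compound.

**Further compounds**

F1 | step 3 | [(2Z)-3-(5-bromothiophen-2-yl)-3-chloroprop-2-en-1-ylidene]dimethylammonium chloride | C[N+](C)=C/C=C(\Cl)c1ccc(Br)s1.[Cl-]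
F2 | step 3 | (2Z)-3-(5-bromothiophen-2-yl)-3-chloroprop-2-enal | O=C/C=C(\Cl)c1ccc(Br)s1
F3 | step 3 | methyl {[(1Z)-1-(5-bromothiophen-2-yl)-3-oxoprop-1-en-1-yl]sulfanyl}acetate | O=C/C=C(\SCC(=O)OC)c1ccc(Br)s1
F4 | step 3 | methyl 5-(5-bromothiophen-2-yl)-3-hydroxy-2,3-dihydrothiophene-2-carboxylate (mixture of diastereomers) | COC(=O)C1SC(c2ccc(Br)s2)=CC1O
F5 | step 3 | methyl 5-(5-bromothiophen-2-yl)thiophene-2-carboxylate | COC(=O)c1ccc(-c2ccc(Br)s2)s1
F6 | step 4 | 4-(5-bromothiophen-2-yl)but-3-yn-1-yl 3-methylbutanoate | CC(C)CC(=O)OCCC#Cc1ccc(Br)s1
F0 | step 6 | none | none
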